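**Retrosynthetic overview**

1. Feature: in the cyclohexene (C1 methyl-bearing, C3 ring A, C4 ring B aroyl, C5 ring C) the C4 aryl ketone lies γ,δ to the C1=C2 double bond. This 4-acylcyclohexene is the product pattern of a Claisen shift, so C3–C4 is cut and the ketone oxygen is joined to C1, giving a (2S,4S)-2-methyl-2-[(E)-2-(ring A)ethenyl]-4-(ring C)-6-(ring B)-3,4-dihydro-2H-pyran.
2. Ring A carries the finished MOM-protected chalcone through the shift, so only acidic MOM removal follows and no base meets the epimerisable C4–H.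
3. Pyran precursor: the alkenyl–ring A bond comes from Suzuki coupling of an (E)-alkenylboronate (held on C2 as a silyl alkyne until then) with a ring A iodide; the C6–ring B bond from Suzuki coupling of a lactone-derived ketene acetal phosphate.
4. Lactone: rhodium-catalysed asymmetric 1,4-addition of the ring C boronic acid to a 6-alkynyl-6-methyl-5,6-dihydropyran-2-one, made by ring-closing metathesis of the acrylate of a carbinol set by asymmetric allylboration of a silyl ynone.
5. Ring order: the four arenes are bought; the oxygen heterocycle is made first (metathesis, then enol ether), the cyclohexene last by the sigmatropic ring contraction.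

Key step: step 19

Assumption: (S)-BINAP is taken to give the 4S lactone 11, by analogy with other 5,6-dihydro-2H-pyran-2-ones; should the sense prove opposite, the antipodal ligand is used. The 3,3'-Br2-BINOL enantiomer that furnishes the (S)-carbinol 8 is the one used in step 3.
Remark: pyran numbering is O1, C2 (methyl), C4 (ring C), C6 (ring B); the 6-aryl dihydropyrans 20–22 and 30 are acid-labile enol ethers and are purified on triethylamine-deactivated silica.

**Ring C boronic acid**

Step 1
Reactants: 1 4-bromobenzene-1,3-diol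
Product: 2 1-bromo-2,4-bis(methoxymethoxy)benzene
Conditions: MOMCl, i-Pr2NEt, CH2Cl2, 0 °C → rt
Reagents that add atoms: chloromethyl methyl ether, COCCl
Why: Base-mediated O-alkylation of both phenols with the reactive α-chloro ether (MOM ether formation) is routine and leaves the aryl bromide untouched.

Step 2
Reactants: 2 1-bromo-2,4-bis(methoxymethoxy)benzene
Product: 5 [2,4-bis(methoxymethoxy)phenyl]boronic acid, via aryllithium 3 (not isolated), via lithium aryltriisopropoxyborate 4 (not isolated)
Conditions: n-BuLi, THF, −78 °C; B(Oi-Pr)3, −78 °C → rt; aq. NH4Cl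
Reagents that add atoms: triisopropyl borate, CC(C)OB(OC(C)C)OC(C)C; water, O
Why: Bromine–lithium exchange is faster than any deprotonation at −78 °C, and trapping the aryllithium with the borate ester followed by mild hydrolysis (lithiation–borylation) should give the boronic acid with both MOM ethers intact.

**Lactone with both stereocentres**

Step 3
Reactants: 6 4-(triisopropylsilyl)but-3-yn-2-one
Product: 8 (3S)-3-methyl-1-(triisopropylsilyl)hex-5-en-1-yn-3-ol, via dioxaborinanyl ether 7 (not isolated)
Conditions: 2-allyl-1,3,2-dioxaborinane, 3,3'-Br2-BINOL (5 mol%, the antipode that leads to the 3S carbinol), t-BuOH, PhMe, rt; aq. NaHCO3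
Reagents that add atoms: 2-allyl-1,3,2-dioxaborinane, C=CCB1OCCCO1
Why: Chiral-biphenol-catalysed asymmetric allylboration of a methyl ketone, a reaction type known for aryl, alkenyl and alkynyl methyl ketones, transfers allyl through a closed six-membered transition state in which the diol-bound boronate distinguishes the methyl from the alkynyl group and so sets the quaternary carbinol centre (S).

Step 4
Reactants: 8 (3S)-3-methyl-1-(triisopropylsilyl)hex-5-en-1-yn-3-ol
Product: 9 (3S)-3-methyl-1-(triisopropylsilyl)hex-5-en-1-yn-3-yl prop-2-enoate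
Conditions: acryloyl chloride, i-Pr2NEt, DMAP (cat.), CH2Cl2, 0 °C → rt
Reagents that add atoms: acryloyl chloride, C=CC(=O)Cl
Why: DMAP-catalysed acylation of the tertiary propargylic alcohol, whose slim alkynyl group keeps it accessible, gives the acrylate needed for ring closure without touching the stereocentre.

Step 5
Reactants: 9 (3S)-3-methyl-1-(triisopropylsilyl)hex-5-en-1-yn-3-yl prop-2-enoate
Product: 10 (6S)-6-methyl-6-[(triisopropylsilyl)ethynyl]-5,6-dihydro-2H-pyran-2-one
Conditions: second-generation Grubbs catalyst (H2IMes)(PCy3)Cl2Ru=CHPh (5 mol%), CH2Cl2 (0.01 M), 40 °C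
Reagents that add atoms: none
Why: Ring-closing metathesis between the terminal alkene and the acrylate is helped by the fully substituted carbinol carbon and should form the six-membered unsaturated lactone with loss of ethene, the silyl-capped alkyne being too hindered for enyne metathesis.

Step 6
Reactants: 10 (6S)-6-methyl-6-[(triisopropylsilyl)ethynyl]-5,6-dihydro-2H-pyran-2-one; 5 [2,4-bis(methoxymethoxy)phenyl]boronic acid
Product: 11 (4S,6S)-4-[2,4-bis(methoxymethoxy)phenyl]-6-methyl-6-[(triisopropylsilyl)ethynyl]oxan-2-one (aryl and alkynyl groups cis)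
Conditions: [Rh(OH)((S)-BINAP)]2 (3 mol% Rh), 5 (3 equiv), dioxane/H2O (10:1), 40 °C
Reagents that add atoms: none
Why: Rhodium-catalysed asymmetric 1,4-addition of an arylboronic acid (Hayashi–Miyaura reaction), established for 5,6-dihydro-2H-pyran-2-ones, sets C4 under control of the BINAP ligand with the aryl group cis to the slim alkynyl group, and any product from the minor enantiomer of 10 is a trans diastereomer that can be separated.

**Ring B boronate**

Step 7
Reactants: 12 5-chlorobenzene-1,3-diol
Product: 13 1-chloro-3,5-bis(methoxymethoxy)benzene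
Conditions: MOMCl, i-Pr2NEt, CH2Cl2, 0 °C → rt
Reagents that add atoms: chloromethyl methyl ether, COCCl
Why: MOM ether formation as in step 1; the chloride is chosen instead of the bromide because it survives n-BuLi in the next step.

Step 8
Reactants: 13 1-chloro-3,5-bis(methoxymethoxy)benzene; 14 1-bromo-3-methylbut-2-ene (prenyl bromide)
Product: 16 5-chloro-1,3-bis(methoxymethoxy)-2-(3-methylbut-2-en-1-yl)benzene, via aryllithium 15 (not isolated)
Conditions: n-BuLi, THF, −20 °C; CuBr·SMe2 (10 mol%), 14, −78 °C → rt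
Reagents that add atoms: none
Why: Directed ortho-metalation takes place at the carbon flanked by both MOM ethers (double chelation) while the aryl chloride is inert to n-BuLi, and copper-catalysed SN2 alkylation of the aryllithium with prenyl bromide installs the prenyl group.

Step 9
Reactants: 16 5-chloro-1,3-bis(methoxymethoxy)-2-(3-methylbut-2-en-1-yl)benzene
Product: 17 2-[3,5-bis(methoxymethoxy)-4-(3-methylbut-2-en-1-yl)phenyl]-4,4,5,5-tetramethyl-1,3,2-dioxaborolane
Conditions: B2pin2, Pd2(dba)3 (2 mol%), XPhos (8 mol%), KOAc, dioxane, 100 °C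
Reagents that add atoms: bis(pinacolato)diboron, CC1(C)OB(OC1(C)C)B1OC(C)(C)C(C)(C)O1
Why: Miyaura borylation of the aryl chloride with a zerovalent palladium–XPhos catalyst tolerates the prenyl alkene and the acetal protecting groups.

**Assembly of the dihydropyran**

Step 10
Reactants: 11 (4S,6S)-4-[2,4-bis(methoxymethoxy)phenyl]-6-methyl-6-[(triisopropylsilyl)ethynyl]oxan-2-one
Product: 19 (2S,4S)-4-[2,4-bis(methoxymethoxy)phenyl]-2-methyl-2-[(triisopropylsilyl)ethynyl]-3,4-dihydro-2H-pyran-6-yl diphenyl phosphate, via potassium enolate 18 (not isolated)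
Conditions: KN(SiMe3)2, THF, −78 °C; (PhO)2P(O)Cl, −78 → 0 °C
Reagents that add atoms: diphenyl phosphorochloridate, O=P(Cl)(Oc1ccccc1)Oc1ccccc1
Why: Deprotonation at the only α-position of the lactone and O-phosphorylation of the enolate gives the ketene acetal phosphate, the standard way to make a lactone carbonyl carbon ready for cross-coupling, and the alkynyl (not yet alkenyl) group on C2 rules out a premature [3,3] shift of this electron-rich ketene acetal.

Step 11
Reactants: 19 ketene acetal phosphate (as in step 10); 17 ring B pinacol boronate (as in step 9)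
Product: 20 (2S,4S)-4-[2,4-bis(methoxymethoxy)phenyl]-6-[3,5-bis(methoxymethoxy)-4-(3-methylbut-2-en-1-yl)phenyl]-2-methyl-2-[(triisopropylsilyl)ethynyl]-3,4-dihydro-2H-pyran
Conditions: PdCl2(dppf) (5 mol%), aq. K3PO4, THF, 50 °C
Reagents that add atoms: none
Why: Suzuki–Miyaura coupling of the ketene acetal phosphate with the unhindered arylboronate forms the C6–ring B bond and gives the 6-aryl enol ether without touching either stereocentre.

Step 12
Reactants: 20 silyl alkyne (as in step 11)
Product: 21 (2S,4S)-4-[2,4-bis(methoxymethoxy)phenyl]-6-[3,5-bis(methoxymethoxy)-4-(3-methylbut-2-en-1-yl)phenyl]-2-ethynyl-2-methyl-3,4-dihydro-2H-pyran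
Conditions: Bu4NF, THF, 0 °C → rt
Reagents that add atoms: none
Why: Fluoride-induced protodesilylation of the alkynylsilane frees the terminal alkyne under conditions to which the enol ether, the MOM ethers and the prenyl group are inert.

Step 13
Reactants: 21 terminal alkyne (as in step 12)
Product: 22 (2S,4S)-4-[2,4-bis(methoxymethoxy)phenyl]-6-[3,5-bis(methoxymethoxy)-4-(3-methylbut-2-en-1-yl)phenyl]-2-methyl-2-[(E)-2-(4,4,5,5-tetramethyl-1,3,2-dioxaborolan-2-yl)ethenyl]-3,4-dihydro-2H-pyran
Conditions: HBpin, Cp2Zr(H)Cl (10 mol%), Et3N (10 mol%), CH2Cl2, rt → 40 °C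
Reagents that add atoms: pinacolborane, CC1(C)OBOC1(C)C
Why: Zirconocene-hydride-catalysed syn hydroboration of the terminal alkyne places boron on the terminal carbon, away from the quaternary centre, and gives only the (E)-alkenylboronate, while the trisubstituted alkenes do not react.

**Ring A iodide carrying the chalcone**

Step 14
Reactants: 23 4-hydroxybenzaldehyde
Product: 24 4-(methoxymethoxy)benzaldehyde
Conditions: MOMCl, i-Pr2NEt, CH2Cl2, 0 °C → rt
Reagents that add atoms: chloromethyl methyl ether, COCCl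
Why: MOM ether formation as in step 1, the aldehyde being inert.

Step 15
Reactants: 25 1-(2,4-dihydroxyphenyl)ethanone
Product: 26 1-(2,4-dihydroxy-3-iodophenyl)ethanone
Conditions: I2, HIO3, EtOH/H2O, 35 °C
Reagents that add atoms: iodine, II; iodic acid, O[I](=O)=O
Why: Electrophilic aromatic iodination with iodine and iodic acid as oxidant should go to C3, the position ortho to both hydroxyl groups and the most nucleophilic site of this ketone, and any 5-iodo isomer would be removed by crystallisation.

Step 16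
Reactants: 26 1-(2,4-dihydroxy-3-iodophenyl)ethanone
Product: 27 1-[3-iodo-2,4-bis(methoxymethoxy)phenyl]ethanone
Conditions: MOMCl, K2CO3, acetone, reflux
Reagents that add atoms: chloromethyl methyl ether, COCCl
Why: O-Alkylation of both phenols under carbonate conditions at reflux, which are forcing enough for the hydrogen-bonded, flanked 2-hydroxyl group.

Step 17
Reactants: 27 1-[3-iodo-2,4-bis(methoxymethoxy)phenyl]ethanone; 24 4-(methoxymethoxy)benzaldehyde
Product: 29 (E)-1-[3-iodo-2,4-bis(methoxymethoxy)phenyl]-3-[4-(methoxymethoxy)phenyl]prop-2-en-1-one, via aldol adduct 28 (not isolated)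
Conditions: KOH, EtOH, rt
Reagents that add atoms: none
Why: Claisen–Schmidt (crossed aldol) condensation of the methyl ketone with the non-enolisable aldehyde gives the (E)-enone by E1cB dehydration, and the aryl iodide and MOM ethers are stable to ethanolic hydroxide.

**Precursor, key step and deprotection**

Step 18
Reactants: 22 (E)-alkenylboronate (as in step 13); 29 chalcone iodide (as in step 17)
Product: 30 (2S,4S)-2-[(E)-2-{2,6-bis(methoxymethoxy)-3-[(E)-3-(4-(methoxymethoxy)phenyl)prop-2-enoyl]phenyl}ethenyl]-4-[2,4-bis(methoxymethoxy)phenyl]-6-[3,5-bis(methoxymethoxy)-4-(3-methylbut-2-en-1-yl)phenyl]-2-methyl-3,4-dihydro-2H-pyran (styryl group and ring C cis)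
Conditions: Pd(OAc)2 (5 mol%), SPhos (10 mol%), K3PO4, THF/H2O (10:1), 40 °C
Reagents that add atoms: none
Why: Suzuki–Miyaura coupling proceeds with retention of alkene geometry, the SPhos ligand copes with the two ortho substituents of the aryl iodide, and the mild conditions leave the chalcone and the allyl vinyl ether unchanged.

Step 19
Reactants: 30 cis-2-methyl-2-styryl-4,6-diaryl-3,4-dihydro-2H-pyran (as in step 18)
Product: 31 (3S,4R,5S)-3-{2,6-bis(methoxymethoxy)-3-[(E)-3-(4-(methoxymethoxy)phenyl)prop-2-enoyl]phenyl}-4-[3,5-bis(methoxymethoxy)-4-(3-methylbut-2-en-1-yl)benzoyl]-5-[2,4-bis(methoxymethoxy)phenyl]-1-methylcyclohex-1-ene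
Conditions: degassed o-xylene (0.01 M), BHT (10 mol%), solid K2CO3 (acid scavenger), sealed tube, 165 °C, dark
Reagents that add atoms: none
Why: The enol ether C5=C6(ring B)–O1 and the tertiary allylic O1–C2 bond with its (E)-styryl group make up an allyl vinyl ether that should undergo a concerted suprafacial [3,3] sigmatropic (Claisen) shift, the known thermal ring contraction of 2-alkenyl-3,4-dihydro-2H-pyrans to 4-acylcyclohexenes. The cyclohexene closes by this sigmatropic ring contraction (O1–C2 cleaved, C5–styryl β-carbon bond formed, the C2–C3–C4 tether forcing a bicyclo[2.2.2]-like boat transition state) and not by an end-to-end cyclisation, and formation of the aryl ketone carbonyl drives it. The new centre C3 of the cyclohexene is set by the E geometry of the styryl group, which keeps ring A on the outside of the boat and therefore cis to the aroyl group. The new centre C4 is set by the quaternary pyran C2, because the styryl carbon can reach C5 only on the pyran face it occupies; with styryl and ring C cis this puts the aroyl group trans to ring C, whose own centre is carried over unchanged. The step needs the [3,3] path to win over ionisation of the doubly activated allylic ether and over retro-[4+2] fragmentation, which the neutral, apolar, acid-free medium and the non-epimerisable quaternary C2 should secure, and it needs an inert enone, for which the chalcone (no enolisable hydrogen, high dilution, exclusion of light) is suited.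

Step 20
Reactants: 31 hepta-MOM derivative of the target (as in step 19)
Product: 32 (3S,4R,5S)-3-{2,6-dihydroxy-3-[(E)-3-(4-hydroxyphenyl)prop-2-enoyl]phenyl}-4-[3,5-dihydroxy-4-(3-methylbut-2-en-1-yl)benzoyl]-5-(2,4-dihydroxyphenyl)-1-methylcyclohex-1-ene
Conditions: 3 M aq. HCl, MeOH/THF, 40 °C
Reagents that add atoms: none
Why: Acid-catalysed acetal exchange with methanol should remove all seven MOM groups as dimethoxymethane under conditions mild enough to keep the prenyl group, the enone and the C4 configuration.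

**Compound list**

1 | 4-bromobenzene-1,3-diol | Oc1ccc(Br)c(O)c1 | starting material
2 | 1-bromo-2,4-bis(methoxymethoxy)benzene | COCOc1ccc(Br)c(OCOC)c1 | intermediate
3 | [2,4-bis(methoxymethoxy)phenyl]lithium | [Li]c1ccc(OCOC)cc1OCOC | intermediate
4 | lithium [2,4-bis(methoxymethoxy)phenyl]tri(propan-2-yloxy)borate | [Li+].CC(C)O[B-](OC(C)C)(OC(C)C)c1ccc(OCOC)cc1OCOC | intermediate
5 | [2,4-bis(methoxymethoxy)phenyl]boronic acid | OB(O)c1ccc(OCOC)cc1OCOC | intermediate
6 | 4-(triisopropylsilyl)but-3-yn-2-one | CC(=O)C#C[Si](C(C)C)(C(C)C)C(C)C | starting material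
7 | 2-{[(3S)-3-methyl-1-(triisopropylsilyl)hex-5-en-1-yn-3-yl]oxy}-1,3,2-dioxaborinane | C[C@@](OB1OCCCO1)(C#C[Si](C(C)C)(C(C)C)C(C)C)CC=C | intermediate
8 | (3S)-3-methyl-1-(triisopropylsilyl)hex-5-en-1-yn-3-ol | C[C@@](O)(C#C[Si](C(C)C)(C(C)C)C(C)C)CC=C | intermediate
9 | (3S)-3-methyl-1-(triisopropylsilyl)hex-5-en-1-yn-3-yl prop-2-enoate | C[C@@](OC(=O)C=C)(C#C[Si](C(C)C)(C(C)C)C(C)C)CC=C | intermediate
10 | (6S)-6-methyl-6-[(triisopropylsilyl)ethynyl]-5,6-dihydro-2H-pyran-2-one | C[C@@]1(C#C[Si](C(C)C)(C(C)C)C(C)C)CC=CC(=O)O1 | intermediate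
11 | (4S,6S)-4-[2,4-bis(methoxymethoxy)phenyl]-6-methyl-6-[(triisopropylsilyl)ethynyl]oxan-2-one | C[C@@]1(C#C[Si](C(C)C)(C(C)C)C(C)C)C[C@H](c2ccc(OCOC)cc2OCOC)CC(=O)O1 | intermediate
12 | 5-chlorobenzene-1,3-diol | Oc1cc(O)cc(Cl)c1 | starting material
13 | 1-chloro-3,5-bis(methoxymethoxy)benzene | COCOc1cc(Cl)cc(OCOC)c1 | intermediate
14 | 1-bromo-3-methylbut-2-ene (prenyl bromide) | CC(C)=CCBr | starting material
15 | [4-chloro-2,6-bis(methoxymethoxy)phenyl]lithium | [Li]c1c(OCOC)cc(Cl)cc1OCOC | intermediate
16 | 5-chloro-1,3-bis(methoxymethoxy)-2-(3-methylbut-2-en-1-yl)benzene | CC(C)=CCc1c(OCOC)cc(Cl)cc1OCOC | intermediate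
17 | 2-[3,5-bis(methoxymethoxy)-4-(3-methylbut-2-en-1-yl)phenyl]-4,4,5,5-tetramethyl-1,3,2-dioxaborolane | CC(C)=CCc1c(OCOC)cc(B2OC(C)(C)C(C)(C)O2)cc1OCOC | intermediate
18 | potassium (2S,4S)-4-[2,4-bis(methoxymethoxy)phenyl]-2-methyl-2-[(triisopropylsilyl)ethynyl]-3,4-dihydro-2H-pyran-6-olate | C[C@@]1(C#C[Si](C(C)C)(C(C)C)C(C)C)C[C@H](c2ccc(OCOC)cc2OCOC)C=C([O-])O1.[K+] | intermediate
19 | (2S,4S)-4-[2,4-bis(methoxymethoxy)phenyl]-2-methyl-2-[(triisopropylsilyl)ethynyl]-3,4-dihydro-2H-pyran-6-yl diphenyl phosphate | C[C@@]1(C#C[Si](C(C)C)(C(C)C)C(C)C)C[C@H](c2ccc(OCOC)cc2OCOC)C=C(OP(=O)(Oc2ccccc2)Oc2ccccc2)O1 | intermediate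
20 | (2S,4S)-4-[2,4-bis(methoxymethoxy)phenyl]-6-[3,5-bis(methoxymethoxy)-4-(3-methylbut-2-en-1-yl)phenyl]-2-methyl-2-[(triisopropylsilyl)ethynyl]-3,4-dihydro-2H-pyran | C[C@@]1(C#C[Si](C(C)C)(C(C)C)C(C)C)C[C@H](c2ccc(OCOC)cc2OCOC)C=C(c2cc(OCOC)c(CC=C(C)C)c(OCOC)c2)O1 | intermediate
21 | (2S,4S)-4-[2,4-bis(methoxymethoxy)phenyl]-6-[3,5-bis(methoxymethoxy)-4-(3-methylbut-2-en-1-yl)phenyl]-2-ethynyl-2-methyl-3,4-dihydro-2H-pyran | C[C@@]1(C#C)C[C@H](c2ccc(OCOC)cc2OCOC)C=C(c2cc(OCOC)c(CC=C(C)C)c(OCOC)c2)O1 | intermediate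
22 | (2S,4S)-4-[2,4-bis(methoxymethoxy)phenyl]-6-[3,5-bis(methoxymethoxy)-4-(3-methylbut-2-en-1-yl)phenyl]-2-methyl-2-[(E)-2-(4,4,5,5-tetramethyl-1,3,2-dioxaborolan-2-yl)ethenyl]-3,4-dihydro-2H-pyran | C[C@@]1(/C=C/B2OC(C)(C)C(C)(C)O2)C[C@H](c2ccc(OCOC)cc2OCOC)C=C(c2cc(OCOC)c(CC=C(C)C)c(OCOC)c2)O1 | intermediate
23 | 4-hydroxybenzaldehyde | O=Cc1ccc(O)cc1 | starting material
24 | 4-(methoxymethoxy)benzaldehyde | COCOc1ccc(C=O)cc1 | intermediate
25 | 1-(2,4-dihydroxyphenyl)ethanone | CC(=O)c1ccc(O)cc1O | starting material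
26 | 1-(2,4-dihydroxy-3-iodophenyl)ethanone | CC(=O)c1ccc(O)c(I)c1O | intermediate
27 | 1-[3-iodo-2,4-bis(methoxymethoxy)phenyl]ethanone | CC(=O)c1ccc(OCOC)c(I)c1OCOC | intermediate
28 | 3-hydroxy-1-[3-iodo-2,4-bis(methoxymethoxy)phenyl]-3-[4-(methoxymethoxy)phenyl]propan-1-one (racemic) | O=C(CC(O)c1ccc(OCOC)cc1)c1ccc(OCOC)c(I)c1OCOC | intermediate
29 | (E)-1-[3-iodo-2,4-bis(methoxymethoxy)phenyl]-3-[4-(methoxymethoxy)phenyl]prop-2-en-1-one | O=C(/C=C/c1ccc(OCOC)cc1)c1ccc(OCOC)c(I)c1OCOC | intermediate
30 | (2S,4S)-2-[(E)-2-{2,6-bis(methoxymethoxy)-3-[(E)-3-(4-(methoxymethoxy)phenyl)prop-2-enoyl]phenyl}ethenyl]-4-[2,4-bis(methoxymethoxy)phenyl]-6-[3,5-bis(methoxymethoxy)-4-(3-methylbut-2-en-1-yl)phenyl]-2-methyl-3,4-dihydro-2H-pyran | C[C@@]1(/C=C/c2c(OCOC)ccc(C(=O)/C=C/c3ccc(OCOC)cc3)c2OCOC)C[C@H](c2ccc(OCOC)cc2OCOC)C=C(c2cc(OCOC)c(CC=C(C)C)c(OCOC)c2)O1 | intermediate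
31 | (3S,4R,5S)-3-{2,6-bis(methoxymethoxy)-3-[(E)-3-(4-(methoxymethoxy)phenyl)prop-2-enoyl]phenyl}-4-[3,5-bis(methoxymethoxy)-4-(3-methylbut-2-en-1-yl)benzoyl]-5-[2,4-bis(methoxymethoxy)phenyl]-1-methylcyclohex-1-ene | CC(C)=CCc1c(OCOC)cc(C(=O)[C@H]2[C@@H](c3c(OCOC)ccc(C(=O)/C=C/c4ccc(OCOC)cc4)c3OCOC)C=C(C)C[C@@H]2c2ccc(OCOC)cc2OCOC)cc1OCOC | intermediate
32 | (3S,4R,5S)-3-{2,6-dihydroxy-3-[(E)-3-(4-hydroxyphenyl)prop-2-enoyl]phenyl}-4-[3,5-dihydroxy-4-(3-methylbut-2-en-1-yl)benzoyl]-5-(2,4-dihydroxyphenyl)-1-methylcyclohex-1-ene | CC(C)=CCc1c(O)cc(C(=O)[C@H]2[C@@H](c3c(O)ccc(C(=O)/C=C/c4ccc(O)cc4)c3O)C=C(C)C[C@@H]2c2ccc(O)cc2O)cc1O | target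

**Step count and risks**

Total steps: 20. Longest linear sequence: 11 steps (steps 3, 4, 5, 6, 10, 11, 12, 13, 18, 19, 20, from ynone 6).

Steps most likely to fail:

Step 19. At the temperature the boat-shaped transition state demands, the electron-poor chalcone double bond may add to the electron-rich enol ether or isomerise, and retro-[4+2] fragmentation of the dihydropyran may begin before the shift is complete, so that material is lost or stereochemical fidelity erodes. The fallback runs the shift on a precursor whose ring A carries only an inert acetyl group and builds the enone afterwards. It sets out from boronate 22 and iodoacetophenone 27, which are coupled (Pd(OAc)2, SPhos, K3PO4, THF/H2O, 40 °C) to the acetyl-bearing cis-2-methyl-2-styryl-dihydropyran F1. Heating F1 as in step 19 should give the acetyl-bearing cyclohexene F2 by the same ring contraction. Claisen–Schmidt condensation of F2 with aldehyde 24 under the mildest hydroxide conditions (Ba(OH)2·8H2O, MeOH, rt), where the methyl ketone enolises far faster than the shielded tertiary C4–H, comes back to the route at 31.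

Step 6. Protodeboronation of the electron-rich ortho-alkoxy arylboronic acid may outrun its transfer to rhodium, and the ligand may not fully override the neighbouring quaternary centre, so that conversion is low or a mixture forms at C4. The fallback is a stoichiometric organocopper conjugate addition under substrate control. It sets out from bromide 2 and lactone 10: 2 is converted into aryllithium 3 (n-BuLi, THF, −78 °C) and then with CuI (0.5 equiv) into lithium bis[2,4-bis(methoxymethoxy)phenyl]cuprate F3. F3 should add to 10 at −78 → −40 °C by axial attack anti to the C6 methyl group and syn to the slim alkyne, giving the lithium enolate of the cis lactone F4. Protonation with aq. NH4Cl comes back to the route at 11.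

Step 20. Under protic acid the freed resorcinol of ring B may add to the prenyl double bond (chroman formation), the 2'-hydroxychalcone may close to a flavanone, and the C4 ketone may ketalise with neighbouring phenols or epimerise through its enol. The fallback cleaves the acetals without protic acid by silyl transfer. It sets out from 31, which is treated with Me3SiOTf and 2,2'-bipyridyl (CH2Cl2/MeCN, 0 °C), conditions that convert aryl MOM ethers into aryl trimethylsilyl ethers, to give the heptakis(trimethylsilyl) ether of the target, F5. Addition of water at neutral pH hydrolyses the silyl ethers and comes back to the route at 32.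

**Further compounds**

F1 | step 19 | (2S,4S)-2-[(E)-2-{3-acetyl-2,6-bis(methoxymethoxy)phenyl}ethenyl]-4-[2,4-bis(methoxymethoxy)phenyl]-6-[3,5-bis(methoxymethoxy)-4-(3-methylbut-2-en-1-yl)phenyl]-2-methyl-3,4-dihydro-2H-pyran | C[C@@]1(/C=C/c2c(OCOC)ccc(C(C)=O)c2OCOC)C[C@H](c2ccc(OCOC)cc2OCOC)C=C(c2cc(OCOC)c(CC=C(C)C)c(OCOC)c2)O1
F2 | step 19 | (3S,4R,5S)-3-[3-acetyl-2,6-bis(methoxymethoxy)phenyl]-4-[3,5-bis(methoxymethoxy)-4-(3-methylbut-2-en-1-yl)benzoyl]-5-[2,4-bis(methoxymethoxy)phenyl]-1-methylcyclohex-1-ene | CC(C)=CCc1c(OCOC)cc(C(=O)[C@H]2[C@@H](c3c(OCOC)ccc(C(C)=O)c3OCOC)C=C(C)C[C@@H]2c2ccc(OCOC)cc2OCOC)cc1OCOC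
F3 | step 6 | lithium bis[2,4-bis(methoxymethoxy)phenyl]cuprate | [Li+].COCOc1ccc([Cu-]c2ccc(OCOC)cc2OCOC)c(OCOC)c1
F4 | step 6 | lithium (2S,4S)-4-[2,4-bis(methoxymethoxy)phenyl]-2-methyl-2-[(triisopropylsilyl)ethynyl]-3,4-dihydro-2H-pyran-6-olate | C[C@@]1(C#C[Si](C(C)C)(C(C)C)C(C)C)C[C@H](c2ccc(OCOC)cc2OCOC)C=C([O-])O1.[Li+]
F5 | step 20 | heptakis(trimethylsilyl) ether of the target | CC(C)=CCc1c(O[Si](C)(C)C)cc(C(=O)[C@H]2[C@@H](c3c(O[Si](C)(C)C)ccc(C(=O)/C=C/c4ccc(O[Si](C)(C)C)cc4)c3O[Si](C)(C)C)C=C(C)C[C@@H]2c2ccc(O[Si](C)(C)C)cc2O[Si](C)(C)C)cc1O[Si](C)(C)C
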